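**Retrosynthetic overview**
- The strategy rests on ring A. Its oxygens at C5, C7 and C8a sit on alternate carbons and C4a carries the acyl carbon C4, which is the pattern of a triketide folded by Claisen closure. A 4-methoxy-2-pyrone carries this chain with the C7 methoxyl already in place.
- Target 19 comes from flavone 15 by Elbs hydroxylation at C8 (para to the C5 hydroxyl), 8-O-methylation and hydrogenolysis. Ring C (O1–C2) comes from cyclodehydration of the o-hydroxyaryl diketone 13.
- Ring A (bond C4a–C8a) comes from Mg(OMe)2 opening and Claisen refolding of the pyrone diketone 11.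
- 11 comes from C-acylation of lithiated 4-methoxy-6-methyl-2-pyrone 7 with the silylated aldol ester 6 (made from ester 3 and aldehyde 2), then desilylation and oxidation.
- Ring order: ring B is bought, ring A forms in step 7, ring C forms in step 8.

Key step: step 7

Assumption: compounds 5, 6, 9 and 10 are carried as racemic mixtures of diastereomers, because both of their stereocenters are erased later (ketone in step 6, sp2 C3 of the flavone in step 8); the target has no stereocenter.

**Step 1**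
Reactants: 1 2,4-dihydroxy-5-methoxybenzaldehyde
Product: 2 2,4-bis(benzyloxy)-5-methoxybenzaldehyde
Conditions: BnBr (2.4 equiv), K2CO3, DMF, 60 °C
Reagents that add atoms: benzyl bromide, BrCc1ccccc1
Why: Williamson ether synthesis; both phenoxides, the chelated 2-OH included at this temperature in DMF, are alkylated and the aldehyde is inert to carbonate.

**Step 2**
Reactants: 3 methyl benzyloxyacetate; 2 2,4-bis(benzyloxy)-5-methoxybenzaldehyde
Product: 5 methyl 2-(benzyloxy)-3-[2,4-bis(benzyloxy)-5-methoxyphenyl]-3-hydroxypropanoate (racemic syn/anti mixture), via lithium ester enolate 4 (not isolated)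
Conditions: LiN(iPr)2, THF, −78 °C; then 2, −78 °C; aq. NH4Cl
Reagents that add atoms: none
Why: lithium enolate aldol addition of a glycolate ester to a non-enolisable aldehyde; the two new stereocenters form without control and need none, since C3 becomes a ketone in step 6 and C2 ends as sp2 C3 of the flavone.

**Step 3**
Reactants: 5 methyl 2-(benzyloxy)-3-[2,4-bis(benzyloxy)-5-methoxyphenyl]-3-hydroxypropanoate
Product: 6 methyl 2-(benzyloxy)-3-[2,4-bis(benzyloxy)-5-methoxyphenyl]-3-[(tert-butyldimethylsilyl)oxy]propanoate (racemic diastereomer mixture)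
Conditions: TBSOTf, 2,6-lutidine, CH2Cl2, 0 °C
Reagents that add atoms: tert-butyldimethylsilyl trifluoromethanesulfonate, CC(C)(C)[Si](C)(C)OS(=O)(=O)C(F)(F)F
Why: silylation of a hindered secondary benzylic alcohol with a silyl triflate and a hindered base; the silyl ether stops retro-aldol cleavage when the ester is later attacked by a carbanion.

**Step 4**
Reactants: 7 4-methoxy-6-methyl-2H-pyran-2-one; 6 methyl 2-(benzyloxy)-3-[2,4-bis(benzyloxy)-5-methoxyphenyl]-3-[(tert-butyldimethylsilyl)oxy]propanoate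
Product: 9 6-{3-(benzyloxy)-4-[2,4-bis(benzyloxy)-5-methoxyphenyl]-4-[(tert-butyldimethylsilyl)oxy]-2-oxobutyl}-4-methoxy-2H-pyran-2-one (racemic diastereomer mixture), via lithiated pyrone 8 (not isolated)
Conditions: 7 (2.2 equiv), LiN(iPr)2 (2.2 equiv), THF, −78 °C; then 6, −78 to −30 °C; aq. NH4Cl
Reagents that add atoms: none
Why: crossed Claisen condensation; the amide base removes a proton from the C6 methyl group of the pyrone (a vinylogous ester enolate) and this carbanion acylates at the methyl ester, which the α-alkoxy group makes more electrophilic, while the second equivalent of anion deprotonates the active methylene of the product and so protects the new ketone.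

**Step 5**
Reactants: 9 6-{3-(benzyloxy)-4-[2,4-bis(benzyloxy)-5-methoxyphenyl]-4-[(tert-butyldimethylsilyl)oxy]-2-oxobutyl}-4-methoxy-2H-pyran-2-one
Product: 10 6-{3-(benzyloxy)-4-[2,4-bis(benzyloxy)-5-methoxyphenyl]-4-hydroxy-2-oxobutyl}-4-methoxy-2H-pyran-2-one (racemic diastereomer mixture)
Conditions: HF·pyridine, pyridine, THF, 0 °C to rt
Reagents that add atoms: none
Why: fluoride-driven cleavage of the silyl ether under buffered, weakly acidic conditions, which avoid retro-aldol cleavage and β-elimination of the β-hydroxy ketone.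

**Step 6**
Reactants: 10 6-{3-(benzyloxy)-4-[2,4-bis(benzyloxy)-5-methoxyphenyl]-4-hydroxy-2-oxobutyl}-4-methoxy-2H-pyran-2-one
Product: 11 6-{3-(benzyloxy)-4-[2,4-bis(benzyloxy)-5-methoxyphenyl]-2,4-dioxobutyl}-4-methoxy-2H-pyran-2-one (racemic; enolisable)
Conditions: Dess–Martin periodinane (1.3 equiv), CH2Cl2, 0 °C to rt
Reagents that add atoms: none
Why: Dess–Martin oxidation of a secondary benzylic alcohol, a standard neutral way from a β-hydroxy ketone to a 1,3-diketone that leaves the pyrone and the benzyl ethers intact.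

**Step 7**
Reactants: 11 6-{3-(benzyloxy)-4-[2,4-bis(benzyloxy)-5-methoxyphenyl]-2,4-dioxobutyl}-4-methoxy-2H-pyran-2-one
Product: 13 2-(benzyloxy)-3-[2,4-bis(benzyloxy)-5-methoxyphenyl]-1-(2,6-dihydroxy-4-methoxyphenyl)propane-1,3-dione (racemic; enolisable), via ring-opened triketo ester 12 (not isolated)
Conditions: Mg(OMe)2 (5 equiv), MeOH, 65 °C; then cold 1 M HCl
Reagents that add atoms: none
Why: Methoxide delivered by Mg(OMe)2 adds to the lactone carbonyl (pyrone C2) and the ring opens to the methyl (2E)-3-methoxy-5,7,9-trioxo ester 12, held as a magnesium chelate; the methylene between the C5 and C7 ketones of this chain (the future C4a) then attacks the ester carbon (the future C8a), methoxide leaves and the cyclohexadienone tautomerises to the arene, so that the C4a–C8a bond and ring A are formed as a 2-acyl-5-methoxyresorcinol. The closest known reaction is the Mg(OMe)2-induced ring opening and Claisen recyclisation of 6-(2-oxoalkyl)-4-methoxy-2-pyrones to acylresorcinols, the laboratory counterpart of the phloroglucinol-type polyketide folding. Ring A closes by a 6-exo-trig attack of the enolate carbon on the ester carbonyl, made easy by the cis arrangement of ester and chain across the C2=C3 bond that is inherited from the pyrone ring. No stereocenter is created; the benzyloxy-bearing carbon stays racemic and enolisable. The step needs Claisen closure at the central methylene to win over aldol closures (vinylogous attack of pyrone C5 on the aryl ketone before ring opening, or attack of the ester α-carbon on a chain ketone after it) and over retro-Claisen cleavage of the 2-benzyloxy-1,3-diketone by methoxide. The methyl enol ether fixes the C7 oxygen and leaves its flanking carbons only weakly nucleophilic, and Mg2+ holds the aryl diketone as a chelated enolate that resists methoxide and is a poor aldol acceptor, while the same chelation places the nucleophilic methylene next to the ester.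

**Step 8**
Reactants: 13 2-(benzyloxy)-3-[2,4-bis(benzyloxy)-5-methoxyphenyl]-1-(2,6-dihydroxy-4-methoxyphenyl)propane-1,3-dione
Product: 15 3-(benzyloxy)-2-[2,4-bis(benzyloxy)-5-methoxyphenyl]-5-hydroxy-7-methoxy-4H-chromen-4-one, via 2-hydroxyflavanone hemiketal 14 (not isolated)
Conditions: NaOAc, AcOH, 100 °C
Reagents that add atoms: none
Why: cyclodehydration of an o-hydroxyaryl 1,3-diketone (closing stage of the Baker–Venkataraman flavone synthesis); a phenol adds to the ring B ketone and water is lost, and because the two hydroxyls of ring A are equivalent by symmetry only one flavone can form, the other hydroxyl becoming the chelated 5-OH.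

**Step 9**
Reactants: 15 3-(benzyloxy)-2-[2,4-bis(benzyloxy)-5-methoxyphenyl]-5-hydroxy-7-methoxy-4H-chromen-4-one
Product: 17 3-(benzyloxy)-2-[2,4-bis(benzyloxy)-5-methoxyphenyl]-5,8-dihydroxy-7-methoxy-4H-chromen-4-one, via potassium aryl 8-sulfate 16 (not isolated)
Conditions: K2S2O8, aq. KOH, pyridine, 15 °C; then aq. HCl, 80 °C
Reagents that add atoms: potassium peroxodisulfate, [K+].[K+].[O-]S(=O)(=O)OOS(=O)(=O)[O-]
Why: Elbs persulfate oxidation; the 5-phenoxide attacks peroxodisulfate through its para carbon C8 in preference to the ortho carbon C6, and acid hydrolysis of the aryl sulfate frees the 8-OH, while benzyl ethers and the pyranone tolerate cold alkali and brief warm dilute acid.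

**Step 10**
Reactants: 17 3-(benzyloxy)-2-[2,4-bis(benzyloxy)-5-methoxyphenyl]-5,8-dihydroxy-7-methoxy-4H-chromen-4-one
Product: 18 3-(benzyloxy)-2-[2,4-bis(benzyloxy)-5-methoxyphenyl]-5-hydroxy-7,8-dimethoxy-4H-chromen-4-one
Conditions: MeI (1.1 equiv), K2CO3 (1.1 equiv), acetone, rt, under argon
Reagents that add atoms: iodomethane, CI
Why: Williamson O-methylation, selective for the 8-OH because the 5-OH is tied up in a hydrogen bond to the C4 carbonyl and is much less nucleophilic; argon keeps the hydroquinone from air oxidation.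

**Step 11**
Reactants: 18 3-(benzyloxy)-2-[2,4-bis(benzyloxy)-5-methoxyphenyl]-5-hydroxy-7,8-dimethoxy-4H-chromen-4-one
Product: 19 3,5-dihydroxy-2-(2,4-dihydroxy-5-methoxyphenyl)-7,8-dimethoxy-4H-chromen-4-one (target)
Conditions: H2 (1 atm), Pd/C, EtOAc/MeOH, rt
Reagents that add atoms: none
Why: catalytic hydrogenolysis of the three benzyl ethers (at C3, C2' and C4'); the methyl ethers and the C2=C3 bond of the flavonol are not touched under these mild conditions.

**Compound list**
1 | 2,4-dihydroxy-5-methoxybenzaldehyde | COc1cc(C=O)c(O)cc1O | starting material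
2 | 2,4-bis(benzyloxy)-5-methoxybenzaldehyde | COc1cc(C=O)c(OCc2ccccc2)cc1OCc1ccccc1 | intermediate
3 | methyl benzyloxyacetate | COC(=O)COCc1ccccc1 | starting material
4 | lithium enolate of methyl benzyloxyacetate (not isolated) | [Li]OC(OC)=COCc1ccccc1 | intermediate
5 | methyl 2-(benzyloxy)-3-[2,4-bis(benzyloxy)-5-methoxyphenyl]-3-hydroxypropanoate (racemic, syn/anti mixture) | COC(=O)C(OCc1ccccc1)C(O)c1cc(OC)c(OCc2ccccc2)cc1OCc1ccccc1 | intermediate
6 | methyl 2-(benzyloxy)-3-[2,4-bis(benzyloxy)-5-methoxyphenyl]-3-[(tert-butyldimethylsilyl)oxy]propanoate (racemic, diastereomer mixture) | COC(=O)C(OCc1ccccc1)C(O[Si](C)(C)C(C)(C)C)c1cc(OC)c(OCc2ccccc2)cc1OCc1ccccc1 | intermediate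
7 | 4-methoxy-6-methyl-2H-pyran-2-one | COC1=CC(=O)OC(C)=C1 | starting material
8 | 6-(lithiomethyl)-4-methoxy-2H-pyran-2-one (not isolated) | [Li]CC1=CC(OC)=CC(=O)O1 | intermediate
9 | 6-{3-(benzyloxy)-4-[2,4-bis(benzyloxy)-5-methoxyphenyl]-4-[(tert-butyldimethylsilyl)oxy]-2-oxobutyl}-4-methoxy-2H-pyran-2-one (racemic, diastereomer mixture) | COC1=CC(=O)OC(CC(=O)C(OCc2ccccc2)C(O[Si](C)(C)C(C)(C)C)c2cc(OC)c(OCc3ccccc3)cc2OCc2ccccc2)=C1 | intermediate
10 | 6-{3-(benzyloxy)-4-[2,4-bis(benzyloxy)-5-methoxyphenyl]-4-hydroxy-2-oxobutyl}-4-methoxy-2H-pyran-2-one (racemic, diastereomer mixture) | COC1=CC(=O)OC(CC(=O)C(OCc2ccccc2)C(O)c2cc(OC)c(OCc3ccccc3)cc2OCc2ccccc2)=C1 | intermediate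
11 | 6-{3-(benzyloxy)-4-[2,4-bis(benzyloxy)-5-methoxyphenyl]-2,4-dioxobutyl}-4-methoxy-2H-pyran-2-one (racemic, enolisable) | COC1=CC(=O)OC(CC(=O)C(OCc2ccccc2)C(=O)c2cc(OC)c(OCc3ccccc3)cc2OCc2ccccc2)=C1 | intermediate
12 | methyl (2E)-8-(benzyloxy)-9-[2,4-bis(benzyloxy)-5-methoxyphenyl]-3-methoxy-5,7,9-trioxonon-2-enoate, present as its magnesium enolate (racemic, not isolated) | COC(=O)/C=C(/OC)CC(=O)CC(=O)C(OCc1ccccc1)C(=O)c1cc(OC)c(OCc2ccccc2)cc1OCc1ccccc1 | intermediate
13 | 2-(benzyloxy)-3-[2,4-bis(benzyloxy)-5-methoxyphenyl]-1-(2,6-dihydroxy-4-methoxyphenyl)propane-1,3-dione (racemic, enolisable) | COc1cc(O)c(c(O)c1)C(=O)C(OCc1ccccc1)C(=O)c1cc(OC)c(OCc2ccccc2)cc1OCc1ccccc1 | intermediate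
14 | 3-(benzyloxy)-2-[2,4-bis(benzyloxy)-5-methoxyphenyl]-2,5-dihydroxy-7-methoxy-2,3-dihydro-4H-chromen-4-one (racemic, diastereomer mixture, not isolated) | COc1cc(O)c2C(=O)C(OCc3ccccc3)C(O)(Oc2c1)c1cc(OC)c(OCc2ccccc2)cc1OCc1ccccc1 | intermediate
15 | 3-(benzyloxy)-2-[2,4-bis(benzyloxy)-5-methoxyphenyl]-5-hydroxy-7-methoxy-4H-chromen-4-one | COc1cc(O)c2c(c1)oc(-c1cc(OC)c(OCc3ccccc3)cc1OCc1ccccc1)c(OCc1ccccc1)c2=O | intermediate
16 | potassium 3-(benzyloxy)-2-[2,4-bis(benzyloxy)-5-methoxyphenyl]-5-hydroxy-7-methoxy-4-oxo-4H-chromen-8-yl sulfate (not isolated) | [K+].COc1cc(O)c2c(c1OS(=O)(=O)[O-])oc(-c1cc(OC)c(OCc3ccccc3)cc1OCc1ccccc1)c(OCc1ccccc1)c2=O | intermediate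
17 | 3-(benzyloxy)-2-[2,4-bis(benzyloxy)-5-methoxyphenyl]-5,8-dihydroxy-7-methoxy-4H-chromen-4-one | COc1cc(O)c2c(c1O)oc(-c1cc(OC)c(OCc3ccccc3)cc1OCc1ccccc1)c(OCc1ccccc1)c2=O | intermediate
18 | 3-(benzyloxy)-2-[2,4-bis(benzyloxy)-5-methoxyphenyl]-5-hydroxy-7,8-dimethoxy-4H-chromen-4-one | COc1cc(O)c2c(c1OC)oc(-c1cc(OC)c(OCc3ccccc3)cc1OCc1ccccc1)c(OCc1ccccc1)c2=O | intermediate
19 | 3,5-dihydroxy-2-(2,4-dihydroxy-5-methoxyphenyl)-7,8-dimethoxy-4H-chromen-4-one (no stereocenter) | COc1cc(-c2oc3c(OC)c(OC)cc(O)c3c(=O)c2O)c(O)cc1O | target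

**Step count**
Total: 11 steps. Longest linear sequence: 11 steps (1 to 19); ester 3 enters in step 2 and pyrone 7 in step 4.

**Steps most likely to fail**

Step 7. Methoxide may cleave the 2-benzyloxy-1,3-diketone by retro-Claisen fragmentation. The deprotonated side chain may also close by vinylogous aldol attack of pyrone C5 on the aryl ketone before the lactone opens, or the opened chain may fold by aldol instead of Claisen condensation. The fallback builds ring A before the second ketone exists. It sets out from 7, 3 and 2 and comes back at 13.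
- Lithiated pyrone 8 (2.2 equiv, THF, −78 °C) is acylated with ester 3 to give 6-[3-(benzyloxy)-2-oxopropyl]-4-methoxy-2H-pyran-2-one F1.
- Mg(OMe)2 in MeOH at 65 °C should open F1 to methyl (2E)-8-(benzyloxy)-3-methoxy-5,7-dioxooct-2-enoate F2 (not isolated). F2 closes by the same Claisen mode, with no distal ketone to interfere, to 2-(benzyloxy)-1-(2,6-dihydroxy-4-methoxyphenyl)ethan-1-one F3.
- Aldehyde 2 is oxidised (Pinnick: NaClO2, NaH2PO4, 2-methyl-2-butene, t-BuOH/H2O) to 2,4-bis(benzyloxy)-5-methoxybenzoic acid F4. F4 is converted with (COCl)2 and catalytic DMF in CH2Cl2 into 2,4-bis(benzyloxy)-5-methoxybenzoyl chloride F5.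
- F3 is deprotonated with LiN(SiMe3)2 (4 equiv, THF, −78 °C) and C-aroylated at its enolate carbon with F5. This direct variant of the Baker–Venkataraman diketone synthesis should give 13.

Step 9. The electron-rich flavone may be degraded oxidatively in alkaline persulfate, and conversion may stay low because the tribenzyl ether dissolves poorly in the aqueous medium. The fallback installs the C8 oxygen by halogenation and copper-mediated C–O coupling. It sets out from 15 and comes back at 19.
- The 5-OH of 15 is benzylated (BnBr, K2CO3, DMF, 80 °C) to 3,5-bis(benzyloxy)-2-[2,4-bis(benzyloxy)-5-methoxyphenyl]-7-methoxy-4H-chromen-4-one F6.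
- Electrophilic iodination with N-iodosuccinimide (cat. CF3CO2H, MeCN, 0 °C) should go to C8, which is para to the 5-alkoxy group and ortho to the 7-methoxyl and O1. It should give 3,5-bis(benzyloxy)-2-[2,4-bis(benzyloxy)-5-methoxyphenyl]-8-iodo-7-methoxy-4H-chromen-4-one F7.
- Ullmann-type methoxylation (NaOMe, CuBr, DMF/MeOH, 100 °C) gives 3,5-bis(benzyloxy)-2-[2,4-bis(benzyloxy)-5-methoxyphenyl]-7,8-dimethoxy-4H-chromen-4-one F8.
- Hydrogenolysis of all four benzyl ethers (H2, Pd/C, EtOAc/MeOH) gives 19.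

Step 4. The pyrone carbanion may take a proton from the α-carbon of the hindered ester instead of acylating it, and the resulting ester enolate may then lose silanolate by β-elimination. The fallback replaces the acylation by an aldol addition and an oxidation. It sets out from 6 and comes back at 9.
- Ester 6 is reduced with iBu2AlH (CH2Cl2, −78 °C) to 2-(benzyloxy)-3-[2,4-bis(benzyloxy)-5-methoxyphenyl]-3-[(tert-butyldimethylsilyl)oxy]propanal F9.
- Lithiated pyrone 8 (1.2 equiv, THF, −78 °C) adds to the aldehyde to give 6-{3-(benzyloxy)-4-[2,4-bis(benzyloxy)-5-methoxyphenyl]-4-[(tert-butyldimethylsilyl)oxy]-2-hydroxybutyl}-4-methoxy-2H-pyran-2-one F10.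
- Dess–Martin oxidation of the new carbinol (CH2Cl2, 0 °C to rt) gives 9.

**Further compounds**
F1 | step 7 | 6-[3-(benzyloxy)-2-oxopropyl]-4-methoxy-2H-pyran-2-one | COC1=CC(=O)OC(CC(=O)COCc2ccccc2)=C1
F2 | step 7 | methyl (2E)-8-(benzyloxy)-3-methoxy-5,7-dioxooct-2-enoate (not isolated) | COC(=O)/C=C(/OC)CC(=O)CC(=O)COCc1ccccc1
F3 | step 7 | 2-(benzyloxy)-1-(2,6-dihydroxy-4-methoxyphenyl)ethan-1-one | COc1cc(O)c(C(=O)COCc2ccccc2)c(O)c1
F4 | step 7 | 2,4-bis(benzyloxy)-5-methoxybenzoic acid | COc1cc(C(=O)O)c(OCc2ccccc2)cc1OCc1ccccc1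
F5 | step 7 | 2,4-bis(benzyloxy)-5-methoxybenzoyl chloride | COc1cc(C(Cl)=O)c(OCc2ccccc2)cc1OCc1ccccc1
F6 | step 9 | 3,5-bis(benzyloxy)-2-[2,4-bis(benzyloxy)-5-methoxyphenyl]-7-methoxy-4H-chromen-4-one | COc1cc(OCc3ccccc3)c2c(c1)oc(-c1cc(OC)c(OCc3ccccc3)cc1OCc1ccccc1)c(OCc1ccccc1)c2=O
F7 | step 9 | 3,5-bis(benzyloxy)-2-[2,4-bis(benzyloxy)-5-methoxyphenyl]-8-iodo-7-methoxy-4H-chromen-4-one | COc1cc(OCc3ccccc3)c2c(c1I)oc(-c1cc(OC)c(OCc3ccccc3)cc1OCc1ccccc1)c(OCc1ccccc1)c2=O
F8 | step 9 | 3,5-bis(benzyloxy)-2-[2,4-bis(benzyloxy)-5-methoxyphenyl]-7,8-dimethoxy-4H-chromen-4-one | COc1cc(OCc3ccccc3)c2c(c1OC)oc(-c1cc(OC)c(OCc3ccccc3)cc1OCc1ccccc1)c(OCc1ccccc1)c2=O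
F9 | step 4 | 2-(benzyloxy)-3-[2,4-bis(benzyloxy)-5-methoxyphenyl]-3-[(tert-butyldimethylsilyl)oxy]propanal (racemic, diastereomer mixture) | O=CC(OCc1ccccc1)C(O[Si](C)(C)C(C)(C)C)c1cc(OC)c(OCc2ccccc2)cc1OCc1ccccc1
F10 | step 4 | 6-{3-(benzyloxy)-4-[2,4-bis(benzyloxy)-5-methoxyphenyl]-4-[(tert-butyldimethylsilyl)oxy]-2-hydroxybutyl}-4-methoxy-2H-pyran-2-one (racemic, diastereomer mixture) | COC1=CC(=O)OC(CC(O)C(OCc2ccccc2)C(O[Si](C)(C)C(C)(C)C)c2cc(OC)c(OCc3ccccc3)cc2OCc2ccccc2)=C1
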